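**Retrosynthetic overview**
1. Target ⇐ global O-debenzylation ⇐ tetrabenzyl ether whose lower dihydropyran ring is closed late by making the aryl–oxygen bond O1–C8a, starting from an open chain that carries a silylated CH2OH group and a plain 4-hydroxybenzyl group (formal dehydrogenative C–H etherification).
2. Enabling feature: in the lower chroman the 7-OH is para to C4a and meta to C8a, so the benzo ring is a masked 4-alkylphenol; in its 4-methoxycyclohexa-2,5-dienone C8a is a β-carbon six atoms from the side-chain oxygen (O1–C2–C3–C4–C4a–C8a), and the para-methoxy group is the leaving group that restores the arene.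
3. Upper trans-3,4-diarylchroman ⇐ C4–C4a Friedel–Crafts ring closure of a benzylic alcohol ⇐ O1–C2 Mitsunobu etherification with 3-(benzyloxy)phenol ⇐ Evans syn-aldol (C3–C4) between a pyrogallol-type arylacetyl imide and the central-ring benzaldehyde.
4. Central-ring aldehyde ⇐ locally C2-symmetric 3,5-bis(benzyloxy)phenylacetic acid: Evans benzylation with a 4-silyloxybenzyl bromide sets lower C3; formylation, then chelation-controlled debenzylation and methylation, tells the two ring oxygens apart.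
5. Ring order: central arene bought; upper pyran ring (step 18) before lower pyran ring (step 20). Stereocentres: lower C3 (step 5), upper C3 (step 15), upper C4 (step 18).

Key step: step 20

Remark on the chemistry: the target is read as (3R,4S) with the two aryl groups trans on the upper chroman and (3R) on the lower chroman. Abbreviations: Bn = benzyl; TIPS = triisopropylsilyl; TBDPS = tert-butyldiphenylsilyl; SC = the side chain (2R)-1-[(tert-butyldiphenylsilyl)oxy]-3-{4-[(triisopropylsilyl)oxy]phenyl}propan-2-yl.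

Step 1
Reactants: 1 4-methylphenol
Product: 2 (4-methylphenoxy)triisopropylsilane
Conditions: TIPSCl, imidazole, DMF, rt
Reagents that add atoms: triisopropylsilyl chloride CC(C)[Si](Cl)(C(C)C)C(C)C
Why: Imidazole-promoted O-silylation of a phenol gives a robust aryl TIPS ether that masks the future lower-ring 7-OH until step 19.

Step 2
Reactants: 2 (4-methylphenoxy)triisopropylsilane
Product: 3 [4-(bromomethyl)phenoxy]triisopropylsilane
Conditions: NBS, AIBN (cat.), PhCF3, 85 °C
Reagents that add atoms: N-bromosuccinimide O=C1CCC(=O)N1Br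
Why: Wohl–Ziegler radical bromination at the only benzylic position should give the alkylating agent, the bulky silyl ether tempering ionic ring bromination.

Step 3
Reactants: 4 methyl 2-(3,5-dihydroxyphenyl)acetate
Product: 6 2-[3,5-bis(benzyloxy)phenyl]acetic acid, via methyl 2-[3,5-bis(benzyloxy)phenyl]acetate 5 (not isolated)
Conditions: BnBr, K2CO3, acetone, reflux; then NaOH, MeOH/H2O, 50 °C; aq. HCl
Reagents that add atoms: benzyl bromide BrCc1ccccc1; sodium hydroxide [Na+].[OH-] (supplies the carboxyl OH oxygen)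
Why: Williamson etherification of both phenols followed by saponification gives a locally C2-symmetric arylacetic acid, so no regiochemical question arises until the ring is formylated.

Step 4
Reactants: 6 2-[3,5-bis(benzyloxy)phenyl]acetic acid; 7 (R)-4-benzyloxazolidin-2-one
Product: 9 (R)-4-benzyl-3-{2-[3,5-bis(benzyloxy)phenyl]acetyl}oxazolidin-2-one, via mixed pivalic anhydride 8 (not isolated)
Conditions: PivCl, Et3N, THF, −20 °C; then 7, LiCl, −20 °C → rt
Reagents that add atoms: none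
Why: N-acylation of the Evans auxiliary through the mixed pivalic anhydride (LiCl/Et3N variant) avoids strong base on the enolisable arylacetyl unit.

Step 5
Reactants: 9 (R)-4-benzyl-3-{2-[3,5-bis(benzyloxy)phenyl]acetyl}oxazolidin-2-one; 3 [4-(bromomethyl)phenoxy]triisopropylsilane
Product: 10 (R)-4-benzyl-3-{(2R)-2-[3,5-bis(benzyloxy)phenyl]-3-[4-(triisopropylsilyloxy)phenyl]propanoyl}oxazolidin-2-one
Conditions: NaHMDS, THF, −78 °C; then 3, −78 → −40 °C
Reagents that add atoms: none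
Why: Evans asymmetric alkylation, in which the chelated (Z)-sodium enolate is benzylated on the face opposite the auxiliary benzyl group; with the (R)-auxiliary this sets the stereocentre as R (the future lower C3), and the minor diastereomer is removable by chromatography.

Step 6
Reactants: 10 the alkylated imide
Product: 11 (2R)-2-[3,5-bis(benzyloxy)phenyl]-3-[4-(triisopropylsilyloxy)phenyl]propan-1-ol
Conditions: LiBH4, MeOH (1.1 equiv), Et2O/THF, 0 °C
Reagents that add atoms: none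
Why: Reductive cleavage of the N-acyl oxazolidinone gives the primary alcohol without touching the now non-acidic benzylic stereocentre and returns the auxiliary.

Step 7
Reactants: 11 the primary alcohol
Product: 12 tert-butyl{(2R)-2-[3,5-bis(benzyloxy)phenyl]-3-[4-(triisopropylsilyloxy)phenyl]propoxy}diphenylsilane
Conditions: TBDPSCl, imidazole, CH2Cl2, rt
Reagents that add atoms: tert-butyl(chloro)diphenylsilane CC(C)(C)[Si](Cl)(c1ccccc1)c1ccccc1
Why: O-silylation gives a TBDPS ether chosen to survive chloroiminium, Lewis-acid and boron chemistry and to be removed only by fluoride inside the key step.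

Step 8
Reactants: 12 the TBDPS ether
Product: 13 2,4-bis(benzyloxy)-6-(SC)benzaldehyde
Conditions: POCl3, DMF, 0 → 60 °C; then aq. NaOAc, rt
Reagents that add atoms: N,N-dimethylformamide CN(C)C=O (formyl carbon); water O (formyl oxygen)
Why: Vilsmeier–Haack formylation of a 5-alkylresorcinol diether should go para to one benzyloxy group and ortho to the alkyl group (two equivalent positions), because the position between the two benzyloxy groups is the more hindered toward the bulky chloroiminium ion.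

Step 9
Reactants: 13 the bis(benzyloxy) aldehyde
Product: 14 4-(benzyloxy)-2-hydroxy-6-(SC)benzaldehyde
Conditions: MgBr2·OEt2, toluene/Et2O, 80 °C; aq. HCl work-up
Reagents that add atoms: none
Why: Chelation-controlled debenzylation, in which Mg(II) held between the formyl oxygen and the ortho benzyloxy oxygen activates only that ether toward bromide, so the two ring oxygens become different.

Step 10
Reactants: 14 the hydroxy aldehyde
Product: 15 4-(benzyloxy)-2-methoxy-6-(SC)benzaldehyde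
Conditions: MeI, K2CO3, acetone, 40 °C
Reagents that add atoms: iodomethane CI
Why: Williamson methylation of the hydrogen-bonded phenol installs the methoxy group next to the future C4 attachment under conditions that an aryl TIPS ether should tolerate.

Step 11
Reactants: 16 2,3-dihydroxy-4-methoxybenzaldehyde
Product: 17 2,3-bis(benzyloxy)-4-methoxybenzaldehyde
Conditions: BnBr, K2CO3, DMF, 60 °C
Reagents that add atoms: benzyl bromide BrCc1ccccc1
Why: Williamson bis-benzylation protects the catechol unit with groups removed only in the last step.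

Step 12
Reactants: 17 2,3-bis(benzyloxy)-4-methoxybenzaldehyde
Product: 19 2-[2,3-bis(benzyloxy)-4-methoxyphenyl]acetaldehyde, via enol ether 18 (not isolated)
Conditions: Ph3P(CH2OMe)Cl, KOtBu, THF, 0 °C → rt; then 2 M HCl, THF, rt
Reagents that add atoms: (methoxymethyl)triphenylphosphonium chloride COC[P+](c1ccccc1)(c1ccccc1)c1ccccc1.[Cl-]; water O
Why: Wittig methoxymethylenation and acid hydrolysis of the enol ether give the one-carbon homologue, used crude because arylacetaldehydes are sensitive.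

Step 13
Reactants: 19 the arylacetaldehyde
Product: 20 2-[2,3-bis(benzyloxy)-4-methoxyphenyl]acetic acid
Conditions: NaClO2, NaH2PO4, 2-methyl-2-butene, t-BuOH/H2O, rt
Reagents that add atoms: sodium chlorite [Na+].[O-]Cl=O
Why: Pinnick oxidation converts the aldehyde to the acid, and the alkene scavenger removes HOCl before it can chlorinate the electron-rich ring.

Step 14
Reactants: 20 the arylacetic acid; 21 (S)-4-benzyloxazolidin-2-one
Product: 23 (S)-4-benzyl-3-{2-[2,3-bis(benzyloxy)-4-methoxyphenyl]acetyl}oxazolidin-2-one, via mixed pivalic anhydride 22 (not isolated)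
Conditions: PivCl, Et3N, THF, −20 °C; then 21, LiCl, −20 °C → rt
Reagents that add atoms: none
Why: N-acylation of the Evans auxiliary as in step 4.

Step 15
Reactants: 23 the (S)-imide; 15 the methoxy aldehyde
Product: 24 (S)-4-benzyl-3-[(2S,3S)-2-[2,3-bis(benzyloxy)-4-methoxyphenyl]-3-[4-(benzyloxy)-2-methoxy-6-(SC)phenyl]-3-hydroxypropanoyl]oxazolidin-2-one
Conditions: Bu2BOTf, i-Pr2NEt, CH2Cl2, −78 → 0 °C; 15, −78 → 0 °C; pH 7 buffer, MeOH, 30% H2O2, 0 °C
Reagents that add atoms: none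
Why: Evans syn-aldol, in which the (Z)-boron enolate reacts through a Zimmerman–Traxler chair on the face fixed by the (S)-auxiliary; this sets the future upper C3 (2S here, 3R in the chroman), and the carbinol centre is ionised later.

Step 16
Reactants: 24 the aldol adduct
Product: 25 (1S,2R)-2-[2,3-bis(benzyloxy)-4-methoxyphenyl]-1-[4-(benzyloxy)-2-methoxy-6-(SC)phenyl]propane-1,3-diol
Conditions: LiBH4, MeOH (1.1 equiv), THF, 0 °C
Reagents that add atoms: none
Why: Mild reductive cleavage of the β-hydroxy imide gives the 1,3-diol without epimerising the α-aryl centre and returns the auxiliary.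

Step 17
Reactants: 25 the diol; 26 3-(benzyloxy)phenol
Product: 27 (1S,2R)-2-[2,3-bis(benzyloxy)-4-methoxyphenyl]-3-[3-(benzyloxy)phenoxy]-1-[4-(benzyloxy)-2-methoxy-6-(SC)phenyl]propan-1-ol
Conditions: PPh3, DIAD, toluene, 0 °C → rt
Reagents that add atoms: none
Why: Mitsunobu etherification should be selective for the unhindered primary hydroxyl over the secondary, di-ortho-flanked benzylic one, and brings in the upper A-ring with the future O1.

Step 18
Reactants: 27 the benzylic alcohol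
Product: 28 (3R,4S)-7-(benzyloxy)-3-[2,3-bis(benzyloxy)-4-methoxyphenyl]-4-[4-(benzyloxy)-2-methoxy-6-(SC)phenyl]chromane
Conditions: Bi(OTf)3 (5 mol%), 4 Å MS, CH2Cl2, −20 → 0 °C
Reagents that add atoms: none
Why: Intramolecular Friedel–Crafts alkylation by the ionised benzylic alcohol at the A-ring carbon para to OBn; in the A(1,3)-strain-minimised cation H-3 lies in the cation plane (poorly aligned for E1 loss), so the tethered arene should add anti to the C3 aryl group and give the 3,4-trans ring (C4 = S).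

Step 19
Reactants: 28 the protected 4-arylchromane
Product: 29 4-{(2R)-2-[5-(benzyloxy)-2-{(3R,4S)-7-(benzyloxy)-3-[2,3-bis(benzyloxy)-4-methoxyphenyl]chroman-4-yl}-3-methoxyphenyl]-3-[(tert-butyldiphenylsilyl)oxy]propyl}phenol
Conditions: KHF2, MeOH/THF, rt
Reagents that add atoms: none
Why: Bifluoride cleaves the phenolic silyl ether selectively (phenoxide is the better leaving group), leaving the alkyl TBDPS ether in place so that exactly one free phenol is present for the oxidation.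

Step 20
Reactants: 29 the free phenol
Product: 33 (3R,4S)-7-(benzyloxy)-3-[2,3-bis(benzyloxy)-4-methoxyphenyl]-4-{4-(benzyloxy)-2-[(3R)-7-hydroxychroman-3-yl]-6-methoxyphenyl}chromane, via quinol methyl ether 30 (not isolated), via desilylated quinol ether 31 (not isolated), via oxa-Michael adduct 32 (not isolated)
Conditions: PhI(OAc)2, MeOH/CH2Cl2, 0 °C; evaporate; TBAF, THF, 0 °C → rt; then TsOH·H2O, rt → 40 °C
Reagents that add atoms: none
Why: Proposed new method: a one-pot oxidative dearomatisation / oxa-Michael / eliminative rearomatisation, in which PhI(OAc)2 turns the 4-alkylphenol (through the aryloxy-λ3-iodane and para capture by methanol) into the 4-alkyl-4-methoxycyclohexa-2,5-dienone 30, fluoride frees the primary alkoxide which adds to a dienone β-carbon (the future C8a) to give 32, and TsOH then promotes enolisation and loss of methanol from C4a (an arenium ion deprotonated at C8a) to restore the benzene ring as the 7-hydroxychroman. The closest known reaction types are the PhI(OAc)2/MeOH synthesis of p-quinol ethers, the oxa-Michael cyclisation of hydroxyalkyl p-quinols, and dearomatisation–Michael–aromatisation sequences with C- and N-nucleophiles; forging an aryl–O bond in this way is the new part. The only ring closed is the lower dihydropyran, by 6-exo-trig oxa-Michael addition forming O1–C8a. No stereocentre of the product is created: the transient C4a/C8a centres are erased on aromatisation, so attack at either β-carbon and every diastereomeric adduct should converge on one product, and C3 is untouched. The step needs chemoselective oxidation of one arene among five (secured by the single free phenol, since iodine(III) must first exchange a ligand at O–H) and para capture by methanol rather than ipso capture by the side-chain oxygen (secured by keeping that oxygen silylated during the oxidation, which excludes the 5-exo spiroether and its rearrangement to the 6-hydroxy isomer). It also needs O- rather than C-addition to the dienone (the alkoxide adds under basic fluoride conditions before acid is introduced, and the nearest nucleophilic carbon of the central ring is flanked on both sides).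

Step 21
Reactants: 33 the tetrabenzyl ether
Product: 34 (3R,4S)-3-(2,3-dihydroxy-4-methoxyphenyl)-4-{4-hydroxy-2-[(3R)-7-hydroxychroman-3-yl]-6-methoxyphenyl}chroman-7-ol (CNP0227211.1)
Conditions: H2 (1 atm), 10% Pd/C, EtOAc/MeOH, rt
Reagents that add atoms: none
Why: Hydrogenolysis of the four aryl benzyl ethers; the chroman O1–C2 bonds are not benzylic and the diarylmethine C–C bonds are inert, so the three stereocentres should be unaffected.

**Compound list**
1 | 4-methylphenol | Cc1ccc(O)cc1 | starting material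
2 | (4-methylphenoxy)triisopropylsilane | Cc1ccc(O[Si](C(C)C)(C(C)C)C(C)C)cc1 | intermediate
3 | [4-(bromomethyl)phenoxy]triisopropylsilane | BrCc1ccc(O[Si](C(C)C)(C(C)C)C(C)C)cc1 | intermediate
4 | methyl 2-(3,5-dihydroxyphenyl)acetate | COC(=O)Cc1cc(O)cc(O)c1 | starting material
5 | methyl 2-[3,5-bis(benzyloxy)phenyl]acetate (not isolated) | COC(=O)Cc1cc(OCc2ccccc2)cc(OCc2ccccc2)c1 | intermediate
6 | 2-[3,5-bis(benzyloxy)phenyl]acetic acid | OC(=O)Cc1cc(OCc2ccccc2)cc(OCc2ccccc2)c1 | intermediate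
7 | (R)-4-benzyloxazolidin-2-one | O=C1N[C@H](Cc2ccccc2)CO1 | starting material
8 | 2-[3,5-bis(benzyloxy)phenyl]acetic pivalic anhydride (not isolated) | CC(C)(C)C(=O)OC(=O)Cc1cc(OCc2ccccc2)cc(OCc2ccccc2)c1 | intermediate
9 | (R)-4-benzyl-3-{2-[3,5-bis(benzyloxy)phenyl]acetyl}oxazolidin-2-one | O=C(Cc1cc(OCc2ccccc2)cc(OCc2ccccc2)c1)N1[C@H](Cc2ccccc2)COC1=O | intermediate
10 | (R)-4-benzyl-3-{(2R)-2-[3,5-bis(benzyloxy)phenyl]-3-[4-(triisopropylsilyloxy)phenyl]propanoyl}oxazolidin-2-one | O=C([C@H](Cc1ccc(O[Si](C(C)C)(C(C)C)C(C)C)cc1)c1cc(OCc2ccccc2)cc(OCc2ccccc2)c1)N1[C@H](Cc2ccccc2)COC1=O | intermediate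
11 | (2R)-2-[3,5-bis(benzyloxy)phenyl]-3-[4-(triisopropylsilyloxy)phenyl]propan-1-ol | OC[C@H](Cc1ccc(O[Si](C(C)C)(C(C)C)C(C)C)cc1)c1cc(OCc2ccccc2)cc(OCc2ccccc2)c1 | intermediate
12 | tert-butyl{(2R)-2-[3,5-bis(benzyloxy)phenyl]-3-[4-(triisopropylsilyloxy)phenyl]propoxy}diphenylsilane | CC(C)(C)[Si](OC[C@H](Cc1ccc(O[Si](C(C)C)(C(C)C)C(C)C)cc1)c1cc(OCc2ccccc2)cc(OCc2ccccc2)c1)(c1ccccc1)c1ccccc1 | intermediate
13 | 2,4-bis(benzyloxy)-6-(SC)benzaldehyde | O=Cc1c(OCc2ccccc2)cc(OCc2ccccc2)cc1[C@H](CO[Si](c1ccccc1)(c1ccccc1)C(C)(C)C)Cc1ccc(O[Si](C(C)C)(C(C)C)C(C)C)cc1 | intermediate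
14 | 4-(benzyloxy)-2-hydroxy-6-(SC)benzaldehyde | O=Cc1c(O)cc(OCc2ccccc2)cc1[C@H](CO[Si](c1ccccc1)(c1ccccc1)C(C)(C)C)Cc1ccc(O[Si](C(C)C)(C(C)C)C(C)C)cc1 | intermediate
15 | 4-(benzyloxy)-2-methoxy-6-(SC)benzaldehyde | O=Cc1c(OC)cc(OCc2ccccc2)cc1[C@H](CO[Si](c1ccccc1)(c1ccccc1)C(C)(C)C)Cc1ccc(O[Si](C(C)C)(C(C)C)C(C)C)cc1 | intermediate
16 | 2,3-dihydroxy-4-methoxybenzaldehyde | COc1ccc(C=O)c(O)c1O | starting material
17 | 2,3-bis(benzyloxy)-4-methoxybenzaldehyde | COc1ccc(C=O)c(OCc2ccccc2)c1OCc1ccccc1 | intermediate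
18 | 2,3-bis(benzyloxy)-1-methoxy-4-(2-methoxyethenyl)benzene, E/Z mixture (not isolated) | COC=Cc1ccc(OC)c(OCc2ccccc2)c1OCc1ccccc1 | intermediate
19 | 2-[2,3-bis(benzyloxy)-4-methoxyphenyl]acetaldehyde | COc1ccc(CC=O)c(OCc2ccccc2)c1OCc1ccccc1 | intermediate
20 | 2-[2,3-bis(benzyloxy)-4-methoxyphenyl]acetic acid | COc1ccc(CC(=O)O)c(OCc2ccccc2)c1OCc1ccccc1 | intermediate
21 | (S)-4-benzyloxazolidin-2-one | O=C1N[C@@H](Cc2ccccc2)CO1 | starting material
22 | 2-[2,3-bis(benzyloxy)-4-methoxyphenyl]acetic pivalic anhydride (not isolated) | COc1ccc(CC(=O)OC(=O)C(C)(C)C)c(OCc2ccccc2)c1OCc1ccccc1 | intermediate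
23 | (S)-4-benzyl-3-{2-[2,3-bis(benzyloxy)-4-methoxyphenyl]acetyl}oxazolidin-2-one | COc1ccc(CC(=O)N2[C@@H](Cc3ccccc3)COC2=O)c(OCc2ccccc2)c1OCc1ccccc1 | intermediate
24 | (S)-4-benzyl-3-[(2S,3S)-2-[2,3-bis(benzyloxy)-4-methoxyphenyl]-3-[4-(benzyloxy)-2-methoxy-6-(SC)phenyl]-3-hydroxypropanoyl]oxazolidin-2-one | COc1ccc([C@@H]([C@H](O)c2c(OC)cc(OCc3ccccc3)cc2[C@H](CO[Si](c2ccccc2)(c2ccccc2)C(C)(C)C)Cc2ccc(O[Si](C(C)C)(C(C)C)C(C)C)cc2)C(=O)N2[C@@H](Cc3ccccc3)COC2=O)c(OCc2ccccc2)c1OCc1ccccc1 | intermediate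
25 | (1S,2R)-2-[2,3-bis(benzyloxy)-4-methoxyphenyl]-1-[4-(benzyloxy)-2-methoxy-6-(SC)phenyl]propane-1,3-diol | COc1ccc([C@@H]([C@H](O)c2c(OC)cc(OCc3ccccc3)cc2[C@H](CO[Si](c2ccccc2)(c2ccccc2)C(C)(C)C)Cc2ccc(O[Si](C(C)C)(C(C)C)C(C)C)cc2)CO)c(OCc2ccccc2)c1OCc1ccccc1 | intermediate
26 | 3-(benzyloxy)phenol | Oc1cccc(OCc2ccccc2)c1 | starting material
27 | (1S,2R)-2-[2,3-bis(benzyloxy)-4-methoxyphenyl]-3-[3-(benzyloxy)phenoxy]-1-[4-(benzyloxy)-2-methoxy-6-(SC)phenyl]propan-1-ol | COc1ccc([C@@H]([C@H](O)c2c(OC)cc(OCc3ccccc3)cc2[C@H](CO[Si](c2ccccc2)(c2ccccc2)C(C)(C)C)Cc2ccc(O[Si](C(C)C)(C(C)C)C(C)C)cc2)COc2cccc(OCc3ccccc3)c2)c(OCc2ccccc2)c1OCc1ccccc1 | intermediate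
28 | (3R,4S)-7-(benzyloxy)-3-[2,3-bis(benzyloxy)-4-methoxyphenyl]-4-[4-(benzyloxy)-2-methoxy-6-(SC)phenyl]chromane | COc1ccc([C@@H]2COc3cc(OCc4ccccc4)ccc3[C@H]2c2c(OC)cc(OCc3ccccc3)cc2[C@H](CO[Si](c2ccccc2)(c2ccccc2)C(C)(C)C)Cc2ccc(O[Si](C(C)C)(C(C)C)C(C)C)cc2)c(OCc2ccccc2)c1OCc1ccccc1 | intermediate
29 | 4-{(2R)-2-[5-(benzyloxy)-2-{(3R,4S)-7-(benzyloxy)-3-[2,3-bis(benzyloxy)-4-methoxyphenyl]chroman-4-yl}-3-methoxyphenyl]-3-[(tert-butyldiphenylsilyl)oxy]propyl}phenol | COc1ccc([C@@H]2COc3cc(OCc4ccccc4)ccc3[C@H]2c2c(OC)cc(OCc3ccccc3)cc2[C@H](CO[Si](c2ccccc2)(c2ccccc2)C(C)(C)C)Cc2ccc(O)cc2)c(OCc2ccccc2)c1OCc1ccccc1 | intermediate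
30 | quinol methyl ether: 29 with the 4-hydroxyphenyl ring converted into a 4-alkyl-4-methoxycyclohexa-2,5-dien-1-one (not isolated) | COc1ccc([C@@H]2COc3cc(OCc4ccccc4)ccc3[C@H]2c2c(OC)cc(OCc3ccccc3)cc2[C@H](CO[Si](c2ccccc2)(c2ccccc2)C(C)(C)C)CC2(OC)C=CC(=O)C=C2)c(OCc2ccccc2)c1OCc1ccccc1 | intermediate
31 | desilylated quinol ether: 30 with free CH2OH (not isolated) | COc1ccc([C@@H]2COc3cc(OCc4ccccc4)ccc3[C@H]2c2c(OC)cc(OCc3ccccc3)cc2[C@H](CO)CC2(OC)C=CC(=O)C=C2)c(OCc2ccccc2)c1OCc1ccccc1 | intermediate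
32 | oxa-Michael adduct: 4a-methoxy-2,3,4,4a,8,8a-hexahydro-7H-chromen-7-one fused at the lower unit, mixture of ring-fusion diastereomers (not isolated) | COc1ccc([C@@H]2COc3cc(OCc4ccccc4)ccc3[C@H]2c2c(OC)cc(OCc3ccccc3)cc2[C@@H]2COC3CC(=O)C=CC3(OC)C2)c(OCc2ccccc2)c1OCc1ccccc1 | intermediate
33 | (3R,4S)-7-(benzyloxy)-3-[2,3-bis(benzyloxy)-4-methoxyphenyl]-4-{4-(benzyloxy)-2-[(3R)-7-hydroxychroman-3-yl]-6-methoxyphenyl}chromane | COc1ccc([C@@H]2COc3cc(OCc4ccccc4)ccc3[C@H]2c2c(OC)cc(OCc3ccccc3)cc2[C@@H]2COc3cc(O)ccc3C2)c(OCc2ccccc2)c1OCc1ccccc1 | intermediate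
34 | (3R,4S)-3-(2,3-dihydroxy-4-methoxyphenyl)-4-{4-hydroxy-2-[(3R)-7-hydroxychroman-3-yl]-6-methoxyphenyl}chroman-7-ol | COc1ccc([C@@H]2COc3cc(O)ccc3[C@H]2c2c(OC)cc(O)cc2[C@@H]2COc3cc(O)ccc3C2)c(O)c1O | target

**Summary**
Total step count: 21. Longest linear sequence: 15 steps (steps 3–10, then 15–21).

**Steps most likely to fail**

1. Step 20 (proposed new method). What may go wrong: addition of the neighbouring resorcinol-type ring carbon to the dienone instead of the alkoxide, incomplete loss of methanol, or dienone–phenol rearrangement under the acid. Fallback (sets out from imide 9, returns at target 34; the same O1–C8a bond is made by known Pd-catalysed aryl halide etherification): commercial 2-bromo-4-hydroxybenzaldehyde is benzylated to 4-(benzyloxy)-2-bromobenzaldehyde F1, reduced with NaBH4 to [4-(benzyloxy)-2-bromophenyl]methanol F2 and brominated with PBr3 to 4-(benzyloxy)-2-bromo-1-(bromomethyl)benzene F3. Alkylation of 9 with F3 under the conditions of step 5 gives the (2R)-imide F4. The conditions of steps 6 to 10 then give in turn the bromo alcohol F5, its TBDPS ether F6, the bis(benzyloxy) aldehyde F7, the hydroxy aldehyde F8 and the methoxy aldehyde F9. Those of steps 15 to 18 give the aldol adduct F10, the diol F11, the aryl ether F12 and the trans-4-arylchromane F13. TBAF frees the primary alcohol F14, and Pd(OAc)2, 2-(di-tert-butylphosphino)-1,1′-binaphthyl and Cs2CO3 in toluene at 80 °C (Buchwald–Hartwig-type intramolecular etherification) close the lower ring to the pentabenzyl ether F15. Hydrogenolysis as in step 21 gives 34.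

2. Step 18. What may go wrong: E1 loss of H-3 from the benzylic cation and re-protonation (erosion of the C3 configuration), closure to the cis isomer or at the carbon between the two A-ring oxygens, or capture of the cation by the silyl ether oxygen or by O-2′. Fallback (sets out from aldehyde 15, using 26 and 19; returns at 28; no free C4 cation next to a preformed C3 centre): the bromomagnesium phenolate of 26 is added to 15 (ortho-selective hydroxyalkylation, para to the benzyloxy group) to give the 2-hydroxybenzhydrol [4-(benzyloxy)-2-hydroxyphenyl][4-(benzyloxy)-2-methoxy-6-(SC)phenyl]methanol F16. Under diarylprolinol silyl ether/acid co-catalysis F16 dehydrates to the ortho-quinone methide, which is trapped by the enamine of aldehyde 19 in a Michael addition/hemiacetalisation to give the trans-3,4-diarylchroman-2-ol F17; C3 is set by the catalyst (the (R)-catalyst is expected to give 3R) and C4 by the anti approach. Ionic reduction of the lactol (Et3SiH, BF3·OEt2, CH2Cl2, −78 °C) gives 28.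

3. Step 8. What may go wrong: attack of the chloroiminium ion at the doubly oxygen-flanked position of the hindered ring, or slow formylation with conversion of the silyl ethers into formates. Fallback (sets out from 12, returns at 13; halogenation and halogen–metal exchange in place of electrophilic formylation): NBS in MeCN at 0 °C gives the aryl bromide 1,5-bis(benzyloxy)-2-bromo-3-(SC)benzene F18. Bromine–lithium exchange (n-BuLi, THF, −78 °C) and a DMF quench give 13.

Further compounds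
F1 | step 20 | 4-(benzyloxy)-2-bromobenzaldehyde | O=Cc1ccc(OCc2ccccc2)cc1Br
F2 | step 20 | [4-(benzyloxy)-2-bromophenyl]methanol | OCc1ccc(OCc2ccccc2)cc1Br
F3 | step 20 | 4-(benzyloxy)-2-bromo-1-(bromomethyl)benzene | BrCc1ccc(OCc2ccccc2)cc1Br
F4 | step 20 | (R)-4-benzyl-3-{(2R)-3-[4-(benzyloxy)-2-bromophenyl]-2-[3,5-bis(benzyloxy)phenyl]propanoyl}oxazolidin-2-one | O=C([C@H](Cc1ccc(OCc2ccccc2)cc1Br)c1cc(OCc2ccccc2)cc(OCc2ccccc2)c1)N1[C@H](Cc2ccccc2)COC1=O
F5 | step 20 | (2R)-3-[4-(benzyloxy)-2-bromophenyl]-2-[3,5-bis(benzyloxy)phenyl]propan-1-ol | OC[C@H](Cc1ccc(OCc2ccccc2)cc1Br)c1cc(OCc2ccccc2)cc(OCc2ccccc2)c1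
F6 | step 20 | TBDPS ether of F5 | CC(C)(C)[Si](OC[C@H](Cc1ccc(OCc2ccccc2)cc1Br)c1cc(OCc2ccccc2)cc(OCc2ccccc2)c1)(c1ccccc1)c1ccccc1
F7 | step 20 | 2,4-bis(benzyloxy)-6-{(2R)-3-[4-(benzyloxy)-2-bromophenyl]-1-[(tert-butyldiphenylsilyl)oxy]propan-2-yl}benzaldehyde | O=Cc1c(OCc2ccccc2)cc(OCc2ccccc2)cc1[C@H](CO[Si](c1ccccc1)(c1ccccc1)C(C)(C)C)Cc1ccc(OCc2ccccc2)cc1Br
F8 | step 20 | 4-(benzyloxy)-2-hydroxy analogue of F7 | O=Cc1c(O)cc(OCc2ccccc2)cc1[C@H](CO[Si](c1ccccc1)(c1ccccc1)C(C)(C)C)Cc1ccc(OCc2ccccc2)cc1Br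
F9 | step 20 | 4-(benzyloxy)-2-methoxy analogue of F7 | O=Cc1c(OC)cc(OCc2ccccc2)cc1[C@H](CO[Si](c1ccccc1)(c1ccccc1)C(C)(C)C)Cc1ccc(OCc2ccccc2)cc1Br
F10 | step 20 | syn-aldol adduct, analogue of 24 with a 4-(benzyloxy)-2-bromophenyl lower ring | COc1ccc([C@@H]([C@H](O)c2c(OC)cc(OCc3ccccc3)cc2[C@H](CO[Si](c2ccccc2)(c2ccccc2)C(C)(C)C)Cc2ccc(OCc3ccccc3)cc2Br)C(=O)N2[C@@H](Cc3ccccc3)COC2=O)c(OCc2ccccc2)c1OCc1ccccc1
F11 | step 20 | diol, analogue of 25 with a 4-(benzyloxy)-2-bromophenyl lower ring | COc1ccc([C@@H]([C@H](O)c2c(OC)cc(OCc3ccccc3)cc2[C@H](CO[Si](c2ccccc2)(c2ccccc2)C(C)(C)C)Cc2ccc(OCc3ccccc3)cc2Br)CO)c(OCc2ccccc2)c1OCc1ccccc1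
F12 | step 20 | aryl ether, analogue of 27 with a 4-(benzyloxy)-2-bromophenyl lower ring | COc1ccc([C@@H]([C@H](O)c2c(OC)cc(OCc3ccccc3)cc2[C@H](CO[Si](c2ccccc2)(c2ccccc2)C(C)(C)C)Cc2ccc(OCc3ccccc3)cc2Br)COc2cccc(OCc3ccccc3)c2)c(OCc2ccccc2)c1OCc1ccccc1
F13 | step 20 | (3R,4S)-trans-4-arylchromane, analogue of 28 with a 4-(benzyloxy)-2-bromophenyl lower ring | COc1ccc([C@@H]2COc3cc(OCc4ccccc4)ccc3[C@H]2c2c(OC)cc(OCc3ccccc3)cc2[C@H](CO[Si](c2ccccc2)(c2ccccc2)C(C)(C)C)Cc2ccc(OCc3ccccc3)cc2Br)c(OCc2ccccc2)c1OCc1ccccc1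
F14 | step 20 | primary alcohol from F13 | COc1ccc([C@@H]2COc3cc(OCc4ccccc4)ccc3[C@H]2c2c(OC)cc(OCc3ccccc3)cc2[C@H](CO)Cc2ccc(OCc3ccccc3)cc2Br)c(OCc2ccccc2)c1OCc1ccccc1
F15 | step 20 | (3R,4S)-7-(benzyloxy)-4-{4-(benzyloxy)-2-[(3R)-7-(benzyloxy)chroman-3-yl]-6-methoxyphenyl}-3-[2,3-bis(benzyloxy)-4-methoxyphenyl]chromane | COc1ccc([C@@H]2COc3cc(OCc4ccccc4)ccc3[C@H]2c2c(OC)cc(OCc3ccccc3)cc2[C@@H]2COc3cc(OCc4ccccc4)ccc3C2)c(OCc2ccccc2)c1OCc1ccccc1
F16 | step 18 | [4-(benzyloxy)-2-hydroxyphenyl][4-(benzyloxy)-2-methoxy-6-(SC)phenyl]methanol, carbinol epimers | OC(c1ccc(OCc2ccccc2)cc1O)c1c(OC)cc(OCc2ccccc2)cc1[C@H](CO[Si](c1ccccc1)(c1ccccc1)C(C)(C)C)Cc1ccc(O[Si](C(C)C)(C(C)C)C(C)C)cc1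
F17 | step 18 | (3R,4S)-7-(benzyloxy)-3-[2,3-bis(benzyloxy)-4-methoxyphenyl]-4-[4-(benzyloxy)-2-methoxy-6-(SC)phenyl]chroman-2-ol, anomers | COc1ccc([C@@H]2C(O)Oc3cc(OCc4ccccc4)ccc3[C@H]2c2c(OC)cc(OCc3ccccc3)cc2[C@H](CO[Si](c2ccccc2)(c2ccccc2)C(C)(C)C)Cc2ccc(O[Si](C(C)C)(C(C)C)C(C)C)cc2)c(OCc2ccccc2)c1OCc1ccccc1
F18 | step 8 | 1,5-bis(benzyloxy)-2-bromo-3-(SC)benzene | Brc1c(OCc2ccccc2)cc(OCc2ccccc2)cc1[C@H](CO[Si](c1ccccc1)(c1ccccc1)C(C)(C)C)Cc1ccc(O[Si](C(C)C)(C(C)C)C(C)C)cc1
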